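**Retrosynthetic overview**
1. Endgame: the acetic acid arm on C3 is carried as a slim ethynyl group (C≡CH to CH2CO2H by hydroboration–oxidation and Pinnick oxidation). The saturated chain comes from an (E)-alkene, made from an (R)-allylic alcohol by allylic diazene transposition (this sets the chain methyl centre); the alcohol comes from an (E)-enone.
2. Key disconnection: the exocyclic C5–CH2 bond at the fully substituted ring carbon C5. It is cut into a C7 5-methoxy-1,2-dioxolane (cation precursor) and a C17 silyl dienol ether that holds the whole chain; together they bring all 24 carbons.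
3. Enabling feature: C5 is bonded to O1 of the O1–O2 bridge of the 1,2-dioxolane ring, so the lone pair on O1 stabilises a cation at C5 (peroxycarbenium ion, C5=O1+). Quaternary C3 is the flap atom of that five-membered envelope and steers the incoming carbon.
4. Ring order: a temporary oxetane ring first (4-exo-tet; it stores the C3–O configuration and is opened by H2O2 with inversion), then the 1,2-dioxolane ring (5-exo-trig hemiketalisation). Both form before the key step; the phenyl ring is bought.
5. Sources of chirality: (R)-pent-4-en-2-ol for C3 and, by relay, C5; a CBS catalyst for the carbinol that is relayed to the chain methyl centre.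

Key step: step 11

Remark: in the Why lines the ring atoms carry the target numbering (O1, O2, C3 with the acetic acid arm or its ethynyl mask, C4, C5 with the long chain); systematic names may number the ring the other way round.
Remark: the small peroxides 6 to 11 should be kept in solution, on small scale and behind a shield.

**Step 1**
Reactants: 1 (R)-pent-4-en-2-ol
Product: 2 (R)-4-hydroxypentan-2-one
Conditions: PdCl2 (10 mol %), CuCl (30 mol %), O2 (1 atm), DMF/H2O 7:1, rt
Reagents that add atoms: water, O
Why: A Tsuji–Wacker oxidation should turn the terminal alkene into the methyl ketone by Markovnikov hydroxypalladation, while the carbinol stereocentre bought with 1 is not involved.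

**Step 2**
Reactants: 2 (R)-4-hydroxypentan-2-one
Product: 3 (2R,4S)-4-methylhex-5-yne-2,4-diol
Conditions: HC≡CMgBr (3 equiv), THF, −78 → −20 °C; sat. aq NH4Cl; chromatography
Reagents that add atoms: ethynylmagnesium bromide, C#C[Mg]Br
Why: In this chelation-controlled Grignard addition the first equivalent makes the magnesium alkoxide, which locks the ketone in a six-membered chelate with the carbinol methyl group equatorial, and the slim acetylide should add axially to set the tertiary carbinol as (4S); the (4R) epimer is a diastereomer and is removed by chromatography.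

**Step 3**
Reactants: 3 (2R,4S)-4-methylhex-5-yne-2,4-diol
Product: 5 (2S,4S)-2-ethynyl-2,4-dimethyloxetane, via secondary mesylate 4 (not isolated)
Conditions: MsCl, Et3N, CH2Cl2, −10 °C; then NaH, THF, 0 → 40 °C
Reagents that add atoms: none
Why: Selective sulfonylation of the less hindered secondary alcohol and a Williamson-type 4-exo-tet closure by the tertiary alkoxide should give the oxetane with inversion at the secondary carbon and with retention at the quaternary carbon, whose C–O bond is not touched.

**Step 4**
Reactants: 5 (2S,4S)-2-ethynyl-2,4-dimethyloxetane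
Product: 6 (2S,4R)-4-hydroperoxy-4-methylhex-5-yn-2-ol
Conditions: anhydrous H2O2 in Et2O (10 equiv), Me3SiOTf (20 mol %), −78 → −20 °C
Reagents that add atoms: hydrogen peroxide, OO
Why: In this Lewis-acid-promoted perhydrolysis of a 2,2-disubstituted oxetane the activated ring oxygen leaves from the tertiary propargylic carbon, the site that best carries positive charge, while H2O2 enters from the rear in a borderline SN2 event driven by strain release, so the C–OO bond should form with inversion and set the (4R) centre that becomes C3 of the target.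

**Step 5**
Reactants: 6 (2S,4R)-4-hydroperoxy-4-methylhex-5-yn-2-ol
Product: 7 (2S,4R)-4-methyl-4-[(triethylsilyl)peroxy]hex-5-yn-2-ol
Conditions: Et3SiCl (1.05 equiv), imidazole, CH2Cl2, −20 → 0 °C
Reagents that add atoms: chlorotriethylsilane, CC[Si](Cl)(CC)CC
Why: The hydroperoxide is more acidic and, through the alpha effect, more nucleophilic than the secondary alcohol, so one equivalent of the silyl chloride should protect it chemoselectively as the silyl peroxide (standard O-silylation, no stereocentre touched).

**Step 6**
Reactants: 7 (2S,4R)-4-methyl-4-[(triethylsilyl)peroxy]hex-5-yn-2-ol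
Product: 8 (4R)-4-methyl-4-[(triethylsilyl)peroxy]hex-5-yn-2-one
Conditions: Dess–Martin periodinane, CH2Cl2, 0 °C → rt
Reagents that add atoms: none
Why: A Dess–Martin oxidation converts the secondary alcohol into the methyl ketone under nearly neutral conditions that silyl peroxides and terminal alkynes tolerate, and it deletes the carbinol stereocentre that has done its work.

**Step 7**
Reactants: 8 (4R)-4-methyl-4-[(triethylsilyl)peroxy]hex-5-yn-2-one
Product: 11 (3R)-3-ethynyl-5-methoxy-3,5-dimethyl-1,2-dioxolane (C5 epimers), via hydroperoxy ketone 9 (not isolated), via peroxyhemiketal 10 (not isolated)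
Conditions: p-TsOH·H2O (10 mol %), MeOH, 0 °C → rt
Reagents that add atoms: methanol, CO
Why: Acid methanolysis frees the hydroperoxide, which closes onto the ketone by 5-exo-trig hemiketalisation to build the 1,2-dioxolane ring, and acid-catalysed exchange of OH for OMe (ketalisation in methanol) gives the storable ketal, whose new C5 centre is an epimer mixture of no consequence because it is ionised in step 11.

**Step 8**
Reactants: 12 7-phenylheptanoic acid
Product: 14 N-methoxy-N-methyl-7-phenylheptanamide, via acyl imidazole 13 (not isolated)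
Conditions: CDI, CH2Cl2, rt; then MeNH(OMe)·HCl, rt
Reagents that add atoms: N,O-dimethylhydroxylamine hydrochloride, CNOC.Cl
Why: Activation by carbonyldiimidazole and aminolysis of the acyl imidazole is a routine amide coupling that gives the Weinreb amide without any stereochemical issue.

**Step 9**
Reactants: 14 N-methoxy-N-methyl-7-phenylheptanamide
Product: 15 2-methyl-10-phenyldec-1-en-4-one
Conditions: CH2=C(CH3)CH2MgCl, THF, −78 → −20 °C; cold sat. aq NH4Cl
Reagents that add atoms: 2-methylallylmagnesium chloride, C=C(C)C[Mg]Cl
Why: In the Weinreb ketone synthesis the chelated tetrahedral adduct stops the allylic Grignard reagent at single addition, and the cold, mild quench should keep the double bond out of conjugation.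

**Step 10**
Reactants: 15 2-methyl-10-phenyldec-1-en-4-one
Product: 16 trimethyl{[(3Z)-2-methyl-10-phenyldeca-1,3-dien-4-yl]oxy}silane
Conditions: Me3SiOTf, Et3N, Et2O, 0 °C; pentane extraction, used crude
Reagents that add atoms: trimethylsilyl triflate, C[Si](C)(C)OS(=O)(=O)C(F)(F)F
Why: In this soft enolisation the doubly activated allylic CH2 should lose its proton rather than the plain CH2 on the other side, because only this path gives the conjugated dienol silane, so the regiochemical problem of the conjugated enone isomer is avoided and the enol ether geometry is of no consequence.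

**Step 11**
Reactants: 11 (3R)-3-ethynyl-5-methoxy-3,5-dimethyl-1,2-dioxolane (C5 epimers); 16 trimethyl{[(3Z)-2-methyl-10-phenyldeca-1,3-dien-4-yl]oxy}silane
Product: 18 (2E)-1-[(3R,5R)-5-ethynyl-3,5-dimethyl-1,2-dioxolan-3-yl]-2-methyl-10-phenyldec-2-en-4-one, via peroxycarbenium triflate 17 (not isolated)
Conditions: Me3SiOTf (20 mol %), 2,6-di-tert-butyl-4-methylpyridine (10 mol %), CH2Cl2, −78 → −40 °C
Reagents that add atoms: none
Why: Me3SiOTf abstracts the methoxy group from either C5 epimer of 11 to give the planar peroxycarbenium ion 17 (C5=O1+), the unhindered terminal CH2 of dienol silane 16 adds to C5, and loss of the silyl group from the resulting silyloxocarbenium ion returns Me3SiOTf and leaves the conjugated enone. The closest known reaction type is the Lewis-acid-mediated Mukaiyama-type substitution of 3-alkoxy-1,2-dioxolanes by enol silanes, silyl ketene acetals and allylsilanes, used here in the vinylogous form that is standard for ordinary ketals. No ring is closed, and the dioxolane ring should pass through with its O–O bond intact because the acid is catalytic and the temperature low. The one new stereocentre, quaternary C5, is controlled by quaternary C3: in the envelope-shaped cation C3 is the flap, its methyl group takes the pseudoequatorial and the rod-like ethynyl group the pseudoaxial position, and inside attack on this envelope (the model for five-membered-ring oxocarbenium ions) comes from the ethynyl face, so the new CH2 should end up cis to ethynyl and the two ring methyl groups cis, as in the target. The step needs facial selectivity, secured by the large size gap between CH3 and C≡CH that an acetate arm would not offer, γ- over α-regioselectivity, secured by the tertiary cation that cannot reach the substituted α-carbon, and (E) geometry, secured by reaction through the s-trans diene and by the preference of the bulky dioxolanylmethyl group to lie trans to the acyl group.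

**Step 12**
Reactants: 18 (2E)-1-[(3R,5R)-5-ethynyl-3,5-dimethyl-1,2-dioxolan-3-yl]-2-methyl-10-phenyldec-2-en-4-one
Product: 19 (2E,4R)-1-[(3R,5R)-5-ethynyl-3,5-dimethyl-1,2-dioxolan-3-yl]-2-methyl-10-phenyldec-2-en-4-ol
Conditions: (S)-2-methyl-CBS-oxazaborolidine (20 mol %), catecholborane (2 equiv), toluene, −78 °C; aqueous work-up
Reagents that add atoms: none
Why: In the Corey–Bakshi–Shibata reduction the (S)-oxazaborolidine binds the ketone anti to its larger, β,β-disubstituted alkenyl arm and passes hydride from catecholborane to one face, which should set the (4R)-carbinol by catalyst control, while catecholborane at −78 °C leaves alkyne, alkene and O–O bond alone.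

**Step 13**
Reactants: 19 (2E,4R)-1-[(3R,5R)-5-ethynyl-3,5-dimethyl-1,2-dioxolan-3-yl]-2-methyl-10-phenyldec-2-en-4-ol
Product: 22 (3R,5R)-3-ethynyl-3,5-dimethyl-5-[(2S,3E)-2-methyl-10-phenyldec-3-en-1-yl]-1,2-dioxolane, via allylic sulfonylhydrazine 20 (not isolated), via allylic diazene 21 (not isolated)
Conditions: PPh3, DEAD, THF, −30 °C; 2-nitrobenzenesulfonylhydrazide (1.1 equiv), −30 °C → rt
Reagents that add atoms: none
Why: A Mitsunobu displacement by the sulfonylhydrazide inverts the carbinol, loss of sulfinic acid on warming gives the allylic diazene, and its concerted retro-ene loss of N2 hands the hydrogen suprafacially to the trisubstituted alkene carbon from the conformer in which allylic 1,3-strain against the cis methyl group holds the carbinyl H in the alkene plane, which should set the chain methyl stereocentre (S here, R after saturation) and an (E)-alkene by 1,3-chirality transfer.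

**Step 14**
Reactants: 22 (3R,5R)-3-ethynyl-3,5-dimethyl-5-[(2S,3E)-2-methyl-10-phenyldec-3-en-1-yl]-1,2-dioxolane
Product: 24 2-{(3R,5R)-3,5-dimethyl-5-[(2S,3E)-2-methyl-10-phenyldec-3-en-1-yl]-1,2-dioxolan-3-yl}acetaldehyde, via alkenylborane 23 (not isolated)
Conditions: (c-C6H11)2BH (1.1 equiv), THF, 0 °C; then 30 % H2O2, pH 7 phosphate buffer, 0 °C
Reagents that add atoms: hydrogen peroxide, OO
Why: In this hydroboration–oxidation the bulky dialkylborane adds anti-Markovnikov to the terminal alkyne much faster than to the branched internal alkene, and buffered oxidation of the alkenylborane gives the enol and hence the aldehyde without base-induced β-elimination of the peroxide.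

**Step 15**
Reactants: 24 2-{(3R,5R)-3,5-dimethyl-5-[(2S,3E)-2-methyl-10-phenyldec-3-en-1-yl]-1,2-dioxolan-3-yl}acetaldehyde
Product: 25 2-{(3R,5R)-3,5-dimethyl-5-[(2S,3E)-2-methyl-10-phenyldec-3-en-1-yl]-1,2-dioxolan-3-yl}acetic acid
Conditions: NaClO2, NaH2PO4, 2-methylbut-2-ene, t-BuOH/H2O, 0 °C → rt
Reagents that add atoms: sodium chlorite, [Na+].[O-]Cl=O
Why: The Pinnick oxidation converts the aldehyde into the acid at mildly acidic pH, where neither the β-peroxy carbonyl unit nor the chain alkene, shielded by the scavenger, should suffer.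

**Step 16**
Reactants: 25 2-{(3R,5R)-3,5-dimethyl-5-[(2S,3E)-2-methyl-10-phenyldec-3-en-1-yl]-1,2-dioxolan-3-yl}acetic acid
Product: 26 2-{(3R,5R)-3,5-dimethyl-5-[(2R)-2-methyl-10-phenyldecyl]-1,2-dioxolan-3-yl}acetic acid
Conditions: KO2CN=NCO2K (excess), AcOH, MeOH, 0 °C → rt
Reagents that add atoms: none
Why: A diimide reduction transfers two hydrogens concertedly to the disubstituted alkene and is the classical way to saturate C=C bonds beside an O–O bond, which it does not reduce, and no stereocentre is touched (the descriptor of the chain centre changes from S to R only through the priority rules).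

**Compound list**
1 | (R)-pent-4-en-2-ol | C=CC[C@@H](C)O | starting material
2 | (R)-4-hydroxypentan-2-one | CC(=O)C[C@@H](C)O | intermediate
3 | (2R,4S)-4-methylhex-5-yne-2,4-diol | C[C@@H](O)C[C@@](C)(C#C)O | intermediate
4 | (2R,4S)-4-hydroxy-4-methylhex-5-yn-2-yl methanesulfonate | C[C@@H](OS(C)(=O)=O)C[C@@](C)(C#C)O | intermediate
5 | (2S,4S)-2-ethynyl-2,4-dimethyloxetane (methyl groups trans) | C[C@H]1C[C@@](C)(C#C)O1 | intermediate
6 | (2S,4R)-4-hydroperoxy-4-methylhex-5-yn-2-ol | C[C@H](O)C[C@](C)(C#C)OO | intermediate
7 | (2S,4R)-4-methyl-4-[(triethylsilyl)peroxy]hex-5-yn-2-ol | C[C@H](O)C[C@](C)(C#C)OO[Si](CC)(CC)CC | intermediate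
8 | (4R)-4-methyl-4-[(triethylsilyl)peroxy]hex-5-yn-2-one | CC(=O)C[C@](C)(C#C)OO[Si](CC)(CC)CC | intermediate
9 | (4R)-4-hydroperoxy-4-methylhex-5-yn-2-one | CC(=O)C[C@](C)(C#C)OO | intermediate
10 | (5R)-5-ethynyl-3,5-dimethyl-1,2-dioxolan-3-ol (hemiketal epimers) | CC1(O)C[C@](C)(C#C)OO1 | intermediate
11 | (3R)-3-ethynyl-5-methoxy-3,5-dimethyl-1,2-dioxolane (C5 epimers) | COC1(C)C[C@](C)(C#C)OO1 | intermediate
12 | 7-phenylheptanoic acid | OC(=O)CCCCCCc1ccccc1 | starting material
13 | 1-(imidazol-1-yl)-7-phenylheptan-1-one | O=C(CCCCCCc1ccccc1)n1ccnc1 | intermediate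
14 | N-methoxy-N-methyl-7-phenylheptanamide | CON(C)C(=O)CCCCCCc1ccccc1 | intermediate
15 | 2-methyl-10-phenyldec-1-en-4-one | C=C(C)CC(=O)CCCCCCc1ccccc1 | intermediate
16 | trimethyl{[(3Z)-2-methyl-10-phenyldeca-1,3-dien-4-yl]oxy}silane | C=C(C)/C=C(\O[Si](C)(C)C)CCCCCCc1ccccc1 | intermediate
17 | (5R)-5-ethynyl-3,5-dimethyl-1,2-dioxolan-3-ylium triflate (peroxycarbenium ion) | CC1=[O+]O[C@@](C)(C#C)C1.[O-]S(=O)(=O)C(F)(F)F | intermediate
18 | (2E)-1-[(3R,5R)-5-ethynyl-3,5-dimethyl-1,2-dioxolan-3-yl]-2-methyl-10-phenyldec-2-en-4-one | O=C(CCCCCCc1ccccc1)/C=C(\C)C[C@]1(C)C[C@](C)(C#C)OO1 | intermediate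
19 | (2E,4R)-1-[(3R,5R)-5-ethynyl-3,5-dimethyl-1,2-dioxolan-3-yl]-2-methyl-10-phenyldec-2-en-4-ol | O[C@H](CCCCCCc1ccccc1)/C=C(\C)C[C@]1(C)C[C@](C)(C#C)OO1 | intermediate
20 | N-{(2E,4S)-1-[(3R,5R)-5-ethynyl-3,5-dimethyl-1,2-dioxolan-3-yl]-2-methyl-10-phenyldec-2-en-4-yl}-2-nitrobenzenesulfonohydrazide | NN([C@@H](CCCCCCc1ccccc1)/C=C(\C)C[C@]1(C)C[C@](C)(C#C)OO1)S(=O)(=O)c1ccccc1[N+](=O)[O-] | intermediate
21 | {(2E,4S)-1-[(3R,5R)-5-ethynyl-3,5-dimethyl-1,2-dioxolan-3-yl]-2-methyl-10-phenyldec-2-en-4-yl}diazene | N=N[C@@H](CCCCCCc1ccccc1)/C=C(\C)C[C@]1(C)C[C@](C)(C#C)OO1 | intermediate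
22 | (3R,5R)-3-ethynyl-3,5-dimethyl-5-[(2S,3E)-2-methyl-10-phenyldec-3-en-1-yl]-1,2-dioxolane | C[C@H](/C=C/CCCCCCc1ccccc1)C[C@]1(C)C[C@](C)(C#C)OO1 | intermediate
23 | dicyclohexyl[(E)-2-{(3R,5R)-3,5-dimethyl-5-[(2S,3E)-2-methyl-10-phenyldec-3-en-1-yl]-1,2-dioxolan-3-yl}ethenyl]borane | C[C@H](/C=C/CCCCCCc1ccccc1)C[C@]1(C)C[C@](C)(/C=C/B(C2CCCCC2)C2CCCCC2)OO1 | intermediate
24 | 2-{(3R,5R)-3,5-dimethyl-5-[(2S,3E)-2-methyl-10-phenyldec-3-en-1-yl]-1,2-dioxolan-3-yl}acetaldehyde | C[C@H](/C=C/CCCCCCc1ccccc1)C[C@]1(C)C[C@](C)(CC=O)OO1 | intermediate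
25 | 2-{(3R,5R)-3,5-dimethyl-5-[(2S,3E)-2-methyl-10-phenyldec-3-en-1-yl]-1,2-dioxolan-3-yl}acetic acid | C[C@H](/C=C/CCCCCCc1ccccc1)C[C@]1(C)C[C@](C)(CC(=O)O)OO1 | intermediate
26 | 2-{(3R,5R)-3,5-dimethyl-5-[(2R)-2-methyl-10-phenyldecyl]-1,2-dioxolan-3-yl}acetic acid | C[C@H](CCCCCCCCc1ccccc1)C[C@]1(C)C[C@](C)(CC(=O)O)OO1 | target

Total step count: 16. Longest linear sequence: 13 (steps 1 to 7 and 11 to 16).

**Steps most likely to fail**

Step 11. Capture of the hindered cation by the long dienol silane may be too slow. Proton loss from the cation, acid-induced breakdown of the O–O bond, attack through the α-carbon or a weak facial preference could then take over.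
- The fallback assembles the chain linearly instead of convergently. It sets out from 11.
- Compound 11 is ionised in the same way in the presence of the small and more reactive 3-methyl-1-(trimethylsilyloxy)buta-1,3-diene F1. This is made from 3-methylbut-2-enal with Me3SiOTf and Et3N and is a classical vinylogous Mukaiyama partner of ketals. The product should be (2E)-4-[(3R,5R)-5-ethynyl-3,5-dimethyl-1,2-dioxolan-3-yl]-3-methylbut-2-enal F2.
- The chain is then added as bis(6-phenylhexyl)zinc F3 (from (6-iodohexyl)benzene, Et2Zn and catalytic CuI) with Ti(OiPr)4 and the (1S,2S)-cyclohexane-1,2-diyl bis(triflamide) ligand. This catalyst-controlled alkylzinc addition should give the (R)-allylic alcohol directly.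
- The route is rejoined at 19 and step 12 is dropped.

Step 4. The ethynyl group lowers the ability of the tertiary carbon to carry charge. Attack of H2O2 may drift to the secondary oxetane carbon, or the opening may turn dissociative and leak configuration.
- The fallback replaces the stereospecific opening by a resolution through the resident carbinol centre. It sets out from diol 3 (the unseparated epimer mixture of step 2 serves as well).
- Acid-catalysed perhydrolysis of the tertiary propargylic alcohol (H2O2, catalytic H2SO4, 0 °C) is a long-known SN1 route to acetylenic hydroperoxides. It gives both C4 epimers, which are diastereomers thanks to the untouched (2R)-carbinol.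
- They are separated by chromatography into (2R,4R)-4-hydroperoxy-4-methylhex-5-yn-2-ol F4 and (2R,4S)-4-hydroperoxy-4-methylhex-5-yn-2-ol F5.
- F4 is silylated as in step 5 to (2R,4R)-4-methyl-4-[(triethylsilyl)peroxy]hex-5-yn-2-ol F6 and oxidised as in step 6. This erases C2 and rejoins the route at 8.

Step 13. The secondary, prenyl-type allylic alcohol may ionise under Mitsunobu activation, with loss of inversion fidelity or attack at the far allyl terminus. Diimide from surplus reagent may also start to reduce the terminal alkyne.
- The fallback uses hydride transfer through a π-allyl palladium complex instead of a sigmatropic diazene shift. It sets out from 19.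
- Compound 19 is esterified (HCO2H, DCC, DMAP) to (2E,4R)-1-[(3R,5R)-5-ethynyl-3,5-dimethyl-1,2-dioxolan-3-yl]-2-methyl-10-phenyldec-2-en-4-yl formate F7.
- Pd2(dba)3 and PBu3 in THF ionise it with inversion and CO2 is lost. The palladium hydride is delivered on the metal face to the more substituted allyl terminus, again anti to the original C–O bond.
- This should give the same (S,E)-alkene and rejoins the route at 22.

**Further compounds**
F1 | step 11 | 3-methyl-1-(trimethylsilyloxy)buta-1,3-diene | C=C(C)/C=C/O[Si](C)(C)C
F2 | step 11 | (2E)-4-[(3R,5R)-5-ethynyl-3,5-dimethyl-1,2-dioxolan-3-yl]-3-methylbut-2-enal | O=C/C=C(\C)C[C@]1(C)C[C@](C)(C#C)OO1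
F3 | step 11 | bis(6-phenylhexyl)zinc | c1ccc(CCCCCC[Zn]CCCCCCc2ccccc2)cc1
F4 | step 4 | (2R,4R)-4-hydroperoxy-4-methylhex-5-yn-2-ol | C[C@@H](O)C[C@](C)(C#C)OO
F5 | step 4 | (2R,4S)-4-hydroperoxy-4-methylhex-5-yn-2-ol | C[C@@H](O)C[C@@](C)(C#C)OO
F6 | step 4 | (2R,4R)-4-methyl-4-[(triethylsilyl)peroxy]hex-5-yn-2-ol | C[C@@H](O)C[C@](C)(C#C)OO[Si](CC)(CC)CC
F7 | step 13 | (2E,4R)-1-[(3R,5R)-5-ethynyl-3,5-dimethyl-1,2-dioxolan-3-yl]-2-methyl-10-phenyldec-2-en-4-yl formate | O=CO[C@H](CCCCCCc1ccccc1)/C=C(\C)C[C@]1(C)C[C@](C)(C#C)OO1
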